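Numbering used throughout: flavone atoms O1, C2–C8a (ring A = C4a–C8a, pyranone ring C, phenyl ring B). Chain atoms run C1′ (CH2 next to phenyl), C2′, C3′ (C=O), C4′, C5′ (stereocentre, on C8), C6′, C7′ (CH2 next to the 4-hydroxy-3-methoxyphenyl ring).

## The problem

The target is the flavonol galangin joined through C8 of ring A to C5′ of a 1,7-diarylheptan-3-one chain. The only stereocentre is C5′ (R), a benzylic methine whose two alkyl arms, CH2CH2Ar and CH2C(=O)CH2CH2Ph, are alike up to the second atom; no other stereocentre exists that could control it. The C8–C5′ bond must be made at C8 and not at the equally electron-rich C6, a choice that a bimolecular attack of ring A on an electrophile does not make cleanly. The chain must end with its single carbonyl at C3′. The molecule carries three acidic OH groups, a flavonol enol (3-OH) that is oxidised under base and air, and a β-(2-hydroxyaryl) ketone. That ketone can close to a hemiketal and lose water under acid, or revert by retro-Michael cleavage under base; either would erase C5′, so the last steps must be neutral. The enabling feature is that C5′ sits on C8, ortho to the phenol oxygen O7, and that the chain carbon two atoms further, C3′, is the one that bears oxygen. The six atoms O7–C7=C8–C5′–C4′–C3′ are therefore the array of an aromatic Claisen rearrangement, in which an O7–C3′ bond is traded for the C8–C5′ bond and a carbinol centre at C3′ hands its configuration to C5′.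

## Retrosynthesis

**15 ⇐ 14.** The three O–benzyl bonds (O3, O5, guaiacyl oxygen) are cut. Benzyl is chosen over acyl or silyl groups because one neutral hydrogenolysis frees everything and leaves the β-aryl ketone alone. The forward step must not touch the ketone or the C2=C3 bond.

**14 ⇐ 13 ⇐ 12 ⇐ 10 (through epoxide 11).** The C3′ carbonyl is traced back to the C3′=C4′ alkene of 10. Both alkene carbons are secondary, so a Wacker oxidation has no bias, and a hydroboration would rest on sterics alone and expose the pyranone carbonyl to a borane. Instead the free O7 of 10 decides: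
- epoxide 11 is opened by O7 at C4′ in a 5-exo closure (ring of O7, C7, C8, C5′, C4′), which leaves the new oxygen on C3′ (12);
- oxidation gives the α-aryloxy ketone 13;
- reductive cleavage of the C4′–O7 bond returns the phenol and leaves C4′ as CH2 (14).

The regiochemistry is thus set by ring size, and the two transient stereocentres are erased.

**10 ⇐ 9 (key disconnection).** The C8–C5′ bond is cut and O7 is joined to C3′, giving the aryl allyl ether 9. This cut is preferred to a direct C8–C5′ union with an enone for three reasons. The chain is delivered from O7 and can reach only an ortho carbon. The configuration of C5′ comes from a carbinol centre, not from a catalyst that must tell two similar arms apart. The allylic alcohol needed is simply the 1,2-reduction product of the enone. Precursor 9 has no C–C bond to ring A and no benzylic stereocentre. The forward reaction must be a suprafacial chair [3,3] shift with full transfer of chirality, ending at C8 and not at C6.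

**9 ⇐ 8 ⇐ 6 + 7.** The O7–C3′ bond is cut to galangin 7 and the allylic alcohol 6. A Mitsunobu reaction joins them with inversion at the most acidic OH of 7, so (R)-6 gives the (S)-ether 8. Benzylation of O3 and O5 afterwards (9) avoids a separate protection sequence on galangin and installs the O5 substituent that steers the shift to C8.

**6 ⇐ 5.** The C3′–H bond is cut: CBS reduction of enone 5 sets the carbinol centre.

**5 ⇐ 3 + 4.** The C4′=C5′ bond is cut by a Horner–Wadsworth–Emmons reaction of the commercial phosphonate 4 with aldehyde 3. This places the carbonyl at C3′ without the regiochemical question of an aldol reaction of 4-phenylbutan-2-one.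

**3 ⇐ 2 ⇐ 1.** Aldehyde 3 comes from commercial alcohol 1 by O-benzylation and oxidation.

## Roads not taken

**Alternative 1:** (the most obvious) Cut C8–C5′ as a Michael/Friedel–Crafts bond: galangin 7 adds through C8 to the free enone A1 under acid, base or a chiral amine or acid catalyst and gives 15 in one step.
- Ring A attacks through C6 as well as C8, giving the regioisomer A2.
- The catalyst alone would have to choose the face of an enone whose β-substituent is an unbranched alkyl chain, with an ambident polyphenol as nucleophile.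
- The addition is reversible under the conditions that promote it, which erodes any ee.
- It is shorter, but both selectivities rest on the catalyst; in the chosen plan they are built into the substrate.

**Alternative 2:** Cut the same bond with ring A as an organometallic: the 8-boryl flavone A3 adds to enone 5 under Rh(acac)(C2H4)2/BINAP catalysis (ligand of the handedness that delivers (R)-C5′), followed by hydrogenolysis to 15.
- Regiochemistry is secure.
- A3 needs benzylation, C8-selective halogenation and borylation of 7 before the key step.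
- Its boron lies between O1 and a benzyloxy group on an electron-rich ring, the least favourable case for transmetalation and the most favourable for protodeboronation.
- The chosen plan reaches its key-step precursor from 7 in two steps and forms the hindered bond intramolecularly.

**Alternative 3:** Cut C4′–C5′ and O7–C3′ together, reading the target as the open form of a 2-hydroxychroman: hetero-Diels–Alder addition of the ortho-quinone methide A4 to the enol ether A5 gives the cyclic ketal A6, which is hydrolysed to 15.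
- A4 has an alkyl-substituted methide carbon with an adjacent CH2 and would tautomerise to an alkenylphenol.
- Any precursor of A4 already needs a C8-selective C–C bond.
- Facial control would need a chiral acid on an unstabilised methide.
- Neither the regiochemical nor the stereochemical problem is solved.

Key step: step 7

Remark: the target is treated as the open keto-phenol written in the SMILES, (R) at C5′; its ring-closed hemiketal is taken as a freely equilibrating form.

## Route

Step 1
Reactants: 1 3-(4-hydroxy-3-methoxyphenyl)propan-1-ol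
Product: 2 3-[4-(benzyloxy)-3-methoxyphenyl]propan-1-ol
Conditions: BnBr, K2CO3, acetone, reflux
Reagents that add atoms: benzyl bromide BrCc1ccccc1
Why: Williamson etherification; carbonate deprotonates only the phenol, so the primary alcohol stays free.

Step 2
Reactants: 2 3-[4-(benzyloxy)-3-methoxyphenyl]propan-1-ol
Product: 3 3-[4-(benzyloxy)-3-methoxyphenyl]propanal
Conditions: Dess–Martin periodinane, CH2Cl2, rt
Reagents that add atoms: none
Why: Dess–Martin oxidation of a primary alcohol stops at the aldehyde and is mild enough for the enolisable product.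

Step 3
Reactants: 3 3-[4-(benzyloxy)-3-methoxyphenyl]propanal; 4 dimethyl (2-oxo-4-phenylbutyl)phosphonate
Product: 5 (4E)-7-[4-(benzyloxy)-3-methoxyphenyl]-1-phenylhept-4-en-3-one
Conditions: 4, NaH, THF, 0 °C; then 3, 0 °C to rt
Reagents that add atoms: none
Why: Horner–Wadsworth–Emmons olefination with a stabilised β-ketophosphonate anion should give the E-enone and fixes the carbonyl at C3′.

Step 4
Reactants: 5 (4E)-7-[4-(benzyloxy)-3-methoxyphenyl]-1-phenylhept-4-en-3-one
Product: 6 (3R,4E)-7-[4-(benzyloxy)-3-methoxyphenyl]-1-phenylhept-4-en-3-ol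
Conditions: (S)-2-methyl-CBS-oxazaborolidine (20 mol %), catecholborane, toluene, −78 °C
Reagents that add atoms: none
Why: CBS reduction; the alkenyl arm acts as the large group and the phenethyl arm as the small one, so the (S)-catalyst should deliver hydride to the face that gives the (R)-carbinol, and at low temperature only 1,2-reduction is expected.

Step 5
Reactants: 6 (3R,4E)-7-[4-(benzyloxy)-3-methoxyphenyl]-1-phenylhept-4-en-3-ol; 7 galangin (3,5,7-trihydroxy-2-phenyl-4H-chromen-4-one)
Product: 8 3,5-dihydroxy-7-{[(3S,4E)-7-[4-(benzyloxy)-3-methoxyphenyl]-1-phenylhept-4-en-3-yl]oxy}-2-phenyl-4H-chromen-4-one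
Conditions: PPh3, DIAD, THF, 0 °C to rt (7 in excess)
Reagents that add atoms: none
Why: Mitsunobu etherification with SN2 inversion turns the (R)-carbinol into the (S)-ether; 7-OH is the most acidic and least hindered hydroxyl of 7, whereas 3-OH and 5-OH are hydrogen-bonded to the C4 carbonyl.

Step 6
Reactants: 8 3,5-dihydroxy-7-{[(3S,4E)-7-[4-(benzyloxy)-3-methoxyphenyl]-1-phenylhept-4-en-3-yl]oxy}-2-phenyl-4H-chromen-4-one
Product: 9 3,5-bis(benzyloxy)-7-{[(3S,4E)-7-[4-(benzyloxy)-3-methoxyphenyl]-1-phenylhept-4-en-3-yl]oxy}-2-phenyl-4H-chromen-4-one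
Conditions: BnBr, K2CO3, Bu4NI (cat.), DMF, 60 °C, Ar
Reagents that add atoms: benzyl bromide BrCc1ccccc1
Why: Williamson etherification of the two remaining hydroxyls (the chelated 5-OH needs the polar solvent and heat); the allyl aryl ether is inert to carbonate, and the O5-benzyl group removes the chelate that would otherwise favour C6 in step 7.

Step 7
Reactants: 9 3,5-bis(benzyloxy)-7-{[(3S,4E)-7-[4-(benzyloxy)-3-methoxyphenyl]-1-phenylhept-4-en-3-yl]oxy}-2-phenyl-4H-chromen-4-one
Product: 10 3,5-bis(benzyloxy)-8-{(3R,4E)-1-[4-(benzyloxy)-3-methoxyphenyl]-7-phenylhept-4-en-3-yl}-7-hydroxy-2-phenyl-4H-chromen-4-one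
Conditions: N,N-diethylaniline, 165 °C, Ar
Reagents that add atoms: none
Why: Aromatic Claisen rearrangement: a concerted suprafacial [3,3] shift through a chair array of O7, C7, C8, C5′, C4′ and C3′ breaks O7–C3′ as C8–C5′ forms, and the 8H-dienone so formed tautomerises to the 7-phenol. The closest known reaction type is the thermal rearrangement of enantioenriched secondary (E)-allyl aryl ethers with 1,3-transfer of chirality, together with the rearrangement of 7-allyloxyflavones to 8-allyl-7-hydroxyflavones. No ring is closed; the six-membered array exists only in the transition state. C5′ is controlled by C3′: with the phenethyl arm pseudo-equatorial the new bond forms on the allyl face that the oxygen leaves, so the (3S,4E) ether should give (R)-C5′ and an (E)-C3′=C4′ double bond. The step needs C8 over C6: O7 can reach only its two ortho carbons, and with O5 benzylated there is no 5-OH to C4=O chelate, so the pyranone conjugation leaves C7–C8 as the bond of higher double-bond character, while C6 is in addition flanked by the benzyloxy group. It needs the equatorial chair over the axial one, which would give the Z-alkene of opposite configuration; the size of the phenethyl arm and the E-alkene favour it. It needs a concerted path, which the neutral, weakly basic medium favours over ionisation of the allylic ether.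

Step 8
Reactants: 10 3,5-bis(benzyloxy)-8-{(3R,4E)-1-[4-(benzyloxy)-3-methoxyphenyl]-7-phenylhept-4-en-3-yl}-7-hydroxy-2-phenyl-4H-chromen-4-one
Product: 12 (9S)-3,5-bis(benzyloxy)-9-{2-[4-(benzyloxy)-3-methoxyphenyl]ethyl}-8-(1-hydroxy-3-phenylpropyl)-2-phenyl-8,9-dihydro-4H-furo[2,3-h]chromen-4-one (diastereomer mixture at the two new centres), via trans-epoxide 11 (not isolated)
Conditions: mCPBA, CH2Cl2, 0 °C to rt; then CSA (10 mol %), rt
Reagents that add atoms: 3-chloroperbenzoic acid O=C(OO)c1cccc(Cl)c1
Why: Peracid epoxidation of the only isolated alkene, then acid-catalysed 5-exo opening by the ortho phenol O7 at C4′, which leaves the new hydroxyl on C3′; the two new centres are erased in steps 9 and 10, and C5′ keeps its geometry (its descriptor changes to S only because C4′ now outranks the aryl carbon).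

Step 9
Reactants: 12 (9S)-3,5-bis(benzyloxy)-9-{2-[4-(benzyloxy)-3-methoxyphenyl]ethyl}-8-(1-hydroxy-3-phenylpropyl)-2-phenyl-8,9-dihydro-4H-furo[2,3-h]chromen-4-one
Product: 13 (9S)-3,5-bis(benzyloxy)-9-{2-[4-(benzyloxy)-3-methoxyphenyl]ethyl}-2-phenyl-8-(3-phenylpropanoyl)-8,9-dihydro-4H-furo[2,3-h]chromen-4-one (epimers at C8 of the furan ring)
Conditions: Dess–Martin periodinane, CH2Cl2, rt
Reagents that add atoms: none
Why: Dess–Martin oxidation of the secondary alcohol; no free phenol is present at this stage, and C5′ is β to the new ketone and not epimerisable.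

Step 10
Reactants: 13 (9S)-3,5-bis(benzyloxy)-9-{2-[4-(benzyloxy)-3-methoxyphenyl]ethyl}-2-phenyl-8-(3-phenylpropanoyl)-8,9-dihydro-4H-furo[2,3-h]chromen-4-one
Product: 14 3,5-bis(benzyloxy)-8-{(3R)-1-[4-(benzyloxy)-3-methoxyphenyl]-5-oxo-7-phenylheptan-3-yl}-7-hydroxy-2-phenyl-4H-chromen-4-one
Conditions: SmI2 (2.5 equiv), THF–MeOH, −78 °C
Reagents that add atoms: none
Why: Samarium diiodide cleavage of an α-heterosubstituted ketone: the ketyl expels the aryloxide O7 and the resulting enolate is protonated by methanol, so C4′ becomes CH2 and its configuration no longer matters; the α-aryloxy ketone should be reduced far more readily than the electron-rich pyranone carbonyl.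

Step 11
Reactants: 14 3,5-bis(benzyloxy)-8-{(3R)-1-[4-(benzyloxy)-3-methoxyphenyl]-5-oxo-7-phenylheptan-3-yl}-7-hydroxy-2-phenyl-4H-chromen-4-one
Product: 15 3,5,7-trihydroxy-8-[(3R)-1-(4-hydroxy-3-methoxyphenyl)-5-oxo-7-phenylheptan-3-yl]-2-phenyl-4H-chromen-4-one (CNP0164153.1)
Conditions: H2 (1 atm), 10% Pd/C, EtOAc–MeOH, rt
Reagents that add atoms: none
Why: Hydrogenolysis of the three benzyl ethers under neutral conditions; the ketone and the tetrasubstituted C2=C3 bond should survive at 1 atm, and no acid or base is present that could open the retro-Michael path at C5′.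

## Compound list

1 | 3-(4-hydroxy-3-methoxyphenyl)propan-1-ol | COc1cc(CCCO)ccc1O | starting material
2 | 3-[4-(benzyloxy)-3-methoxyphenyl]propan-1-ol | COc1cc(CCCO)ccc1OCc1ccccc1 | intermediate
3 | 3-[4-(benzyloxy)-3-methoxyphenyl]propanal | COc1cc(CCC=O)ccc1OCc1ccccc1 | intermediate
4 | dimethyl (2-oxo-4-phenylbutyl)phosphonate | COP(=O)(CC(=O)CCc1ccccc1)OC | starting material
5 | (4E)-7-[4-(benzyloxy)-3-methoxyphenyl]-1-phenylhept-4-en-3-one | COc1cc(CC/C=C/C(=O)CCc2ccccc2)ccc1OCc1ccccc1 | intermediate
6 | (3R,4E)-7-[4-(benzyloxy)-3-methoxyphenyl]-1-phenylhept-4-en-3-ol | COc1cc(CC/C=C/[C@H](O)CCc2ccccc2)ccc1OCc1ccccc1 | intermediate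
7 | galangin (3,5,7-trihydroxy-2-phenyl-4H-chromen-4-one) | O=c1c(O)c(-c2ccccc2)oc2cc(O)cc(O)c12 | starting material
8 | 3,5-dihydroxy-7-{[(3S,4E)-7-[4-(benzyloxy)-3-methoxyphenyl]-1-phenylhept-4-en-3-yl]oxy}-2-phenyl-4H-chromen-4-one | COc1cc(CC/C=C/[C@H](CCc2ccccc2)Oc2cc(O)c3c(=O)c(O)c(-c4ccccc4)oc3c2)ccc1OCc1ccccc1 | intermediate
9 | 3,5-bis(benzyloxy)-7-{[(3S,4E)-7-[4-(benzyloxy)-3-methoxyphenyl]-1-phenylhept-4-en-3-yl]oxy}-2-phenyl-4H-chromen-4-one | COc1cc(CC/C=C/[C@H](CCc2ccccc2)Oc2cc(OCc3ccccc3)c3c(=O)c(OCc4ccccc4)c(-c4ccccc4)oc3c2)ccc1OCc1ccccc1 | intermediate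
10 | 3,5-bis(benzyloxy)-8-{(3R,4E)-1-[4-(benzyloxy)-3-methoxyphenyl]-7-phenylhept-4-en-3-yl}-7-hydroxy-2-phenyl-4H-chromen-4-one | COc1cc(CC[C@H](/C=C/CCc2ccccc2)c2c(O)cc(OCc3ccccc3)c3c(=O)c(OCc4ccccc4)c(-c4ccccc4)oc23)ccc1OCc1ccccc1 | intermediate
11 | trans-epoxide of 10 at C3′–C4′ (both faces; C5′ geometry as in 10, descriptor S): 3,5-bis(benzyloxy)-8-{3-[4-(benzyloxy)-3-methoxyphenyl]-1-[3-(2-phenylethyl)oxiran-2-yl]propyl}-7-hydroxy-2-phenyl-4H-chromen-4-one | COc1cc(CC[C@H](C2OC2CCc2ccccc2)c2c(O)cc(OCc3ccccc3)c3c(=O)c(OCc4ccccc4)c(-c4ccccc4)oc23)ccc1OCc1ccccc1 | intermediate (not isolated)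
12 | (9S)-3,5-bis(benzyloxy)-9-{2-[4-(benzyloxy)-3-methoxyphenyl]ethyl}-8-(1-hydroxy-3-phenylpropyl)-2-phenyl-8,9-dihydro-4H-furo[2,3-h]chromen-4-one (mixture at C8 and the carbinol carbon) | COc1cc(CC[C@@H]2C(C(O)CCc3ccccc3)Oc3cc(OCc4ccccc4)c4c(=O)c(OCc5ccccc5)c(-c5ccccc5)oc4c32)ccc1OCc1ccccc1 | intermediate
13 | (9S)-3,5-bis(benzyloxy)-9-{2-[4-(benzyloxy)-3-methoxyphenyl]ethyl}-2-phenyl-8-(3-phenylpropanoyl)-8,9-dihydro-4H-furo[2,3-h]chromen-4-one (epimers at C8) | COc1cc(CC[C@@H]2C(C(=O)CCc3ccccc3)Oc3cc(OCc4ccccc4)c4c(=O)c(OCc5ccccc5)c(-c5ccccc5)oc4c32)ccc1OCc1ccccc1 | intermediate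
14 | 3,5-bis(benzyloxy)-8-{(3R)-1-[4-(benzyloxy)-3-methoxyphenyl]-5-oxo-7-phenylheptan-3-yl}-7-hydroxy-2-phenyl-4H-chromen-4-one | COc1cc(CC[C@H](CC(=O)CCc2ccccc2)c2c(O)cc(OCc3ccccc3)c3c(=O)c(OCc4ccccc4)c(-c4ccccc4)oc23)ccc1OCc1ccccc1 | intermediate
15 | 3,5,7-trihydroxy-8-[(3R)-1-(4-hydroxy-3-methoxyphenyl)-5-oxo-7-phenylheptan-3-yl]-2-phenyl-4H-chromen-4-one | COc1cc(CC[C@H](CC(=O)CCc2ccccc2)c2c(O)cc(O)c3c(=O)c(O)c(-c4ccccc4)oc23)ccc1O | target

## Step count and least certain steps

Total steps: 11. Longest linear sequence: 11 (1 → 2 → 3 → 5 → 6 → 8 → 9 → 10 → 12 → 13 → 14 → 15; compounds 4 and 7 are bought).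

**Step 7 (key step).** Most likely to go wrong:
- migration to C6 in competition with C8;
- loss of configuration, either through the chair with the phenethyl arm axial (Z-alkene of opposite configuration at C5′, which must be removed before step 8) or through ionisation and recombination of the secondary allylic ether;
- further rearrangement of the ortho-alkenylphenol on prolonged heating.

Fallback: block C6. The detour sets out from 8. Bromination with NBS in DMF at 0 °C, directed by the chelated 5-OH to its ortho carbon, should give the 6-bromo ether F1. Benzylation as in step 6 gives the 6-bromo bis(benzyl) ether F2. Its thermal rearrangement can end only at C8 and gives the 6-bromo phenol F3. Reduction with HCO2Na and Pd(PPh3)4 in DMF removes the bromine and comes back to the route at 10.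

**Step 5.** Most likely to go wrong: alkylation at O3 in competition with O7, or partial SN2′ or ion-pair substitution that lowers the ee of the ether. Fallback: leave only O7 free. The detour sets out from 7. Peracetylation (Ac2O, pyridine) gives galangin triacetate F4. Selective removal of the 7-acetate (PhSH, imidazole, NMP, 0 °C) gives 3,5-di-O-acetylgalangin F5. Mitsunobu reaction of F5 with 6 gives the diacetate ether F6. Methanolysis with K2CO3 followed by BnBr in the same flask comes back to the route at 9.

**Step 8.** Most likely to go wrong: 6-endo opening of the epoxide at C3′ (which would put the oxygen on C4′), slow cyclisation of one epoxide diastereomer, or oxidation of the electron-rich phenol ring by the peracid. Fallback: drop the phenol relay. The detour sets out from 10. Benzylation of O7 (BnBr, K2CO3, DMF) gives the tetrabenzyl alkene F7. Hydroboration with 9-BBN, which should place boron on the less hindered C3′, followed by NaBO3 oxidation, gives the C3′ alcohol F8; here the pyranone carbonyl has to survive the borane. Dess–Martin oxidation gives the tetrabenzyl ketone F9. Hydrogenolysis as in step 11 comes back to the route at 15.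

**Step 10.** Most likely to go wrong: electron transfer to the pyranone carbonyl (ketyl formation, pinacol coupling or saturation of C2=C3), or further reduction of the liberated ketone. Fallback: a redox-neutral isomerisation in place of oxidation and reduction. It sets out from 12. With RuH2(CO)(PPh3)3 and xantphos in toluene at 135 °C, the hydrogen taken from the carbinol is returned to cleave the C4′–O7 bond of the α-aryloxy ketone formed in the flask. It comes back to the route at 14 without any new isolated compound.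

## Further compounds

F1 | step 7 | 6-bromo-3,5-dihydroxy-7-{[(3S,4E)-7-[4-(benzyloxy)-3-methoxyphenyl]-1-phenylhept-4-en-3-yl]oxy}-2-phenyl-4H-chromen-4-one | COc1cc(CC/C=C/[C@H](CCc2ccccc2)Oc2c(Br)c(O)c3c(=O)c(O)c(-c4ccccc4)oc3c2)ccc1OCc1ccccc1
F2 | step 7 | 3,5-bis(benzyloxy)-6-bromo-7-{[(3S,4E)-7-[4-(benzyloxy)-3-methoxyphenyl]-1-phenylhept-4-en-3-yl]oxy}-2-phenyl-4H-chromen-4-one | COc1cc(CC/C=C/[C@H](CCc2ccccc2)Oc2c(Br)c(OCc3ccccc3)c3c(=O)c(OCc4ccccc4)c(-c4ccccc4)oc3c2)ccc1OCc1ccccc1
F3 | step 7 | 3,5-bis(benzyloxy)-6-bromo-8-{(3R,4E)-1-[4-(benzyloxy)-3-methoxyphenyl]-7-phenylhept-4-en-3-yl}-7-hydroxy-2-phenyl-4H-chromen-4-one | COc1cc(CC[C@H](/C=C/CCc2ccccc2)c2c(O)c(Br)c(OCc3ccccc3)c3c(=O)c(OCc4ccccc4)c(-c4ccccc4)oc23)ccc1OCc1ccccc1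
F4 | step 5 | 3,5,7-tri-O-acetylgalangin (4-oxo-2-phenyl-4H-chromene-3,5,7-triyl triacetate) | CC(=O)Oc1cc(OC(C)=O)c2c(=O)c(OC(C)=O)c(-c3ccccc3)oc2c1
F5 | step 5 | 3,5-di-O-acetylgalangin (7-hydroxy-4-oxo-2-phenyl-4H-chromene-3,5-diyl diacetate) | CC(=O)Oc1cc(O)cc2oc(-c3ccccc3)c(OC(C)=O)c(=O)c12
F6 | step 5 | 7-{[(3S,4E)-7-[4-(benzyloxy)-3-methoxyphenyl]-1-phenylhept-4-en-3-yl]oxy}-4-oxo-2-phenyl-4H-chromene-3,5-diyl diacetate | COc1cc(CC/C=C/[C@H](CCc2ccccc2)Oc2cc(OC(C)=O)c3c(=O)c(OC(C)=O)c(-c4ccccc4)oc3c2)ccc1OCc1ccccc1
F7 | step 8 | 3,5,7-tris(benzyloxy)-8-{(3R,4E)-1-[4-(benzyloxy)-3-methoxyphenyl]-7-phenylhept-4-en-3-yl}-2-phenyl-4H-chromen-4-one | COc1cc(CC[C@H](/C=C/CCc2ccccc2)c2c(OCc3ccccc3)cc(OCc3ccccc3)c3c(=O)c(OCc4ccccc4)c(-c4ccccc4)oc23)ccc1OCc1ccccc1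
F8 | step 8 | 3,5,7-tris(benzyloxy)-8-{(3R)-1-[4-(benzyloxy)-3-methoxyphenyl]-5-hydroxy-7-phenylheptan-3-yl}-2-phenyl-4H-chromen-4-one (both carbinol epimers) | COc1cc(CC[C@H](CC(O)CCc2ccccc2)c2c(OCc3ccccc3)cc(OCc3ccccc3)c3c(=O)c(OCc4ccccc4)c(-c4ccccc4)oc23)ccc1OCc1ccccc1
F9 | step 8 | 3,5,7-tris(benzyloxy)-8-{(3R)-1-[4-(benzyloxy)-3-methoxyphenyl]-5-oxo-7-phenylheptan-3-yl}-2-phenyl-4H-chromen-4-one | COc1cc(CC[C@H](CC(=O)CCc2ccccc2)c2c(OCc3ccccc3)cc(OCc3ccccc3)c3c(=O)c(OCc4ccccc4)c(-c4ccccc4)oc23)ccc1OCc1ccccc1
F0 | step 10 | none | none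
A1 | alternative 1 | (4E)-7-(4-hydroxy-3-methoxyphenyl)-1-phenylhept-4-en-3-one | COc1cc(CC/C=C/C(=O)CCc2ccccc2)ccc1O
A2 | alternative 1 | 3,5,7-trihydroxy-6-[1-(4-hydroxy-3-methoxyphenyl)-5-oxo-7-phenylheptan-3-yl]-2-phenyl-4H-chromen-4-one (C6 regioisomer, configuration undefined) | COc1cc(CCC(CC(=O)CCc2ccccc2)c2c(O)cc3oc(-c4ccccc4)c(O)c(=O)c3c2O)ccc1O
A3 | alternative 2 | 3,5,7-tris(benzyloxy)-2-phenyl-8-(4,4,5,5-tetramethyl-1,3,2-dioxaborolan-2-yl)-4H-chromen-4-one | CC1(C)OB(OC1(C)C)c1c(OCc2ccccc2)cc(OCc2ccccc2)c2c(=O)c(OCc3ccccc3)c(-c3ccccc3)oc12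
A4 | alternative 3 | 3,5-dihydroxy-8-[3-(4-hydroxy-3-methoxyphenyl)propylidene]-2-phenyl-4H-chromene-4,7(8H)-dione (ortho-quinone methide) | COc1cc(CCC=C2C(=O)C=C(O)C3=C2OC(c2ccccc2)=C(O)C3=O)ccc1O
A5 | alternative 3 | 2-methoxy-4-phenylbut-1-ene | C=C(OC)CCc1ccccc1
A6 | alternative 3 | 3,5-dihydroxy-10-[2-(4-hydroxy-3-methoxyphenyl)ethyl]-8-methoxy-2-phenyl-8-(2-phenylethyl)-9,10-dihydro-4H,8H-pyrano[2,3-f]chromen-4-one (cyclic ketal, configuration undefined) | COc1cc(CCC2CC(CCc3ccccc3)(OC)Oc3cc(O)c4c(=O)c(O)c(-c5ccccc5)oc4c32)ccc1O
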